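The last reading of the green run, at 4.00 min, stands at 10.2% of target. The flask asked about holds 20 µM of free catalyst, against 30 µM in green.

all flasks: starting material 0.041 M
- green: second substrate 0.041 M; coupling partner 0.041 M (fed, over 2.0 min); free catalyst 30 µM; run made earlier; the fed solution adds 0.20 times the starting volume
- flask: second substrate 0.0410 M; coupling partner 0.0410 M (fed, over 2.0 min); free catalyst 20 µM; the fed solution adds 0.20 times the starting volume; time 20 min

green run (percent of the starting material charged): time / min: target / % = 0.833: 1.8; 1.50: 2.7; 2.50: 7.8; 3.00: 9.5; 4.00: 10.2

(scatter of a reading: 0.5 percentage points)

- the moment within 20 min at which there is most target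
- the amount of target, in percent of the starting material charged, at that time
- the first time at which target reaches 5.5%, in the same percent, in min

- amounts are per litre of the starting volume; all of the dose is in the solution fed
- what was read earlier has a scatter of 0.5 percentage points, one standard deviation
- steps that have been proposed: starting material + free catalyst <-> catalyst intermediate A; coupling partner + catalyst intermediate A <-> free catalyst + target; second substrate + free catalyst <-> catalyst intermediate B; coupling partner + catalyst intermediate B -> free catalyst + second product
- no earlier run changes the charge of free catalyst; that part of a forecast is a guess

One molecule of coupling partner can be followed to its fork. With catalyst intermediate A it gives target, and with catalyst intermediate B it gives second product. Green charged 0.041 M of coupling partner and 0.041 M of starting material. Suppose the charge of coupling partner in green has reacted by the last reading. Then the fork chance, the share of coupling partner ending as target (its selectivity), reads 10.2%. The last rise, 0.7 percentage points, stands against a scatter of 0.5 points, so this plateau is a reading and not a certainty. Both branches pass through catalyst, so the reckoning takes the chance as independent of the catalyst charge. That is a guess, since no earlier run varies it. The reckoning then puts the peak of the flask at 10.2%.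

Next comes the clock. Green holds 1.50 times the catalyst of the flask. Taking green's last reading as its peak and stretching that time by this factor puts the peak of the flask at 6.00 min. Interpolated readings put green at the asked level at 2.05 min, which stretches to 3.07 min. This link is weak, as the feed lasts 2.0 min in both flasks and is set by the dosing, not by the catalyst charge. Reforged, the factor acts on the time past the feed. The reckoned peak moves to 5.00 min and the reckoned crossing to 2.07 min, and these are the numbers committed to.

The forecast says 10.5% at 7.5 min and a crossing at 2.5 min, holding that “Both channels scale with catalyst”.

The flask gives 11.0% at 5.06 min and crosses the asked level at 1.95 min, against the 10.2%, 5.00 min and 2.07 min reckoned here.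

    starting material + free catalyst ⇌ catalyst intermediate A (K = 22.6 L mol⁻¹, k = 380 L mol⁻¹ s⁻¹)
    coupling partner + catalyst intermediate A ⇌ free catalyst + target (K = 2.00, k = 322 L mol⁻¹ s⁻¹)
    second substrate + free catalyst ⇌ catalyst intermediate B (K = 30.7 L mol⁻¹, k = 719 L mol⁻¹ s⁻¹)
    coupling partner + catalyst intermediate B → free catalyst + second product (k = 13100 L mol⁻¹ s⁻¹)

At 1.97 min in the flask, the step of coupling partner with catalyst intermediate B uses coupling partner 4.0 times as fast as the step to target, forward rates alone, a forward fork chance of 20.0% at that moment, and at 20.0 min in the flask that forward ratio is 2.5, a forward chance of 28.2%, against the 10.2% carried from green. In the neighbour flask with 0.16 M of coupling partner, the carried chance gives 39.8%, while that flask holds 76.3% of target at 20.0 min, with second substrate at 0%.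

The runs were computed from invented constants; scatter was added.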